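**Plan**
1. The chain is numbered C1 (ArCH2) to C12 (furfuryl CH2); ring A is the hydroquinone, ring B the furan. The retrosynthesis cuts C9–C10 together with C11–CH3 first (a three-component union), then C1–C2 with C3–CH3, then C4–C5, then C5–C6 with C7–CH3.
2. Enabling feature: in the C10=C11 alkene, the CH carbon C10 carries the chain carbon C9 cis to the methyl on C11, and C11 also carries C12, which is bound to C2 of ring B. This is the pattern left by syn addition of CH3–metal across the terminal alkyne of 2-propargyl-4-methylfuran, which puts a carbon–metal bond on C10 for coupling to the sp3 carbon C9.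
3. Forward order: ring B is made first by dehydrative aromatisation of a butenolide–propargyl adduct; ring A is bought as 2,6-dimethylhydroquinone and one of its methyl groups becomes C1. The chain grows from a C6–C9 unit to the C5 aldehyde, then gains the C2–C4 propargyl unit, the arene, the C9 iodide and finally the alkyne of ring B.
4. Stereochemistry: C5 (R) comes from a chiral phosphoric acid-catalysed allenylboration of an (E)-enal. All three (E)-alkenes come from syn-methylalumination of terminal alkynes followed by bond formation with retention.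
5. Protection: TBS ethers on both phenols and on the C5 hydroxyl, removed together in the last step.

Key step: step 11

Assumption: (R)-TRIP is taken to direct the allenylboronate to the Re face of enal 11, as it does with aryl and alkenyl aldehydes; the configuration of 12 would be checked by Mosher ester analysis before material is carried on.

**Route**

Step 1
Reactants: 1 4-methylfuran-2(5H)-one
Product: 3 4-methyl-2-(prop-2-yn-1-yl)furan, via hemiketal 2 (not isolated)
Conditions: propargyl bromide, Mg, HgCl2 (cat.), Et2O, 0 °C; then 1 (inverse addition, 1.0 equiv of Grignard reagent), Et2O, −78 °C; aq. NH4Cl; p-TsOH (cat.), CH2Cl2, rt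
Reagents that add atoms: propargyl bromide, C#CCBr
Why: Allenylmagnesium bromide should add 1,2 to the lactone carbonyl of the β-substituted butenolide through a cyclic SE2' transition state and so deliver a propargyl group, and the cyclic hemiketal 2 then loses water under acid to aromatise (the known butenolide-to-2-substituted-furan conversion), which fixes the 2,4-substitution of ring B without ambiguity.

Step 2
Reactants: 4 2,6-dimethylbenzene-1,4-diol
Product: 5 2,6-dimethyl-1,4-bis(tert-butyldimethylsilyloxy)benzene
Conditions: TBSCl (2.5 equiv), imidazole, DMF, 40 °C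
Reagents that add atoms: tert-butyldimethylsilyl chloride, CC(C)(C)[Si](C)(C)Cl
Why: Imidazole-mediated silylation (Corey conditions) should mask both phenols of the oxidation-prone hydroquinone as silyl ethers that fluoride removes at the end.

Step 3
Reactants: 5 2,6-dimethyl-1,4-bis(tert-butyldimethylsilyloxy)benzene
Product: 6 2-(bromomethyl)-6-methyl-1,4-bis(tert-butyldimethylsilyloxy)benzene
Conditions: NBS (1.0 equiv), AIBN (5 mol %), PhCF3, 80 °C
Reagents that add atoms: N-bromosuccinimide, O=C1CCC(=O)N1Br
Why: Wohl–Ziegler radical bromination in a non-polar solvent should attack a benzylic C–H bond in preference to the hindered ring positions, and since the two methyl groups are equivalent one equivalent of NBS should give the monobromide as the main product.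

Step 4
Reactants: 7 tert-butyl(but-3-yn-1-yloxy)dimethylsilane
Product: 10 (2E)-5-(tert-butyldimethylsilyloxy)-3-methylpent-2-en-1-ol, via alkenylalane 8 (not isolated), via lithium alanate 9 (not isolated)
Conditions: Me3Al (2 equiv), Cp2ZrCl2 (0.25 equiv), CH2Cl2, 0 °C → rt; volatiles removed; n-BuLi, hexane, 0 °C; (CH2O)n, THF, rt; aq. work-up
Reagents that add atoms: trimethylaluminium, C[Al](C)C; formaldehyde (used as paraformaldehyde), C=O
Why: Negishi zirconium-catalysed syn-methylalumination of the terminal alkyne, ate-complex formation and hydroxymethylation with formaldehyde should give the (E)-trisubstituted allylic alcohol, its geometry fixed by the syn addition and by retention in the C–C bond formation.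

Step 5
Reactants: 10 (2E)-5-(tert-butyldimethylsilyloxy)-3-methylpent-2-en-1-ol
Product: 11 (2E)-5-(tert-butyldimethylsilyloxy)-3-methylpent-2-enal
Conditions: MnO2 (15 equiv), CH2Cl2, rt
Reagents that add atoms: none
Why: MnO2 oxidises allylic alcohols selectively to enals and should neither touch the silyl ether nor isomerise the alkene.

Step 6
Reactants: 11 (2E)-5-(tert-butyldimethylsilyloxy)-3-methylpent-2-enal
Product: 12 (4R,5E)-8-(tert-butyldimethylsilyloxy)-6-methyloct-5-en-1-yn-4-ol
Conditions: allenylboronic acid pinacol ester (1.5 equiv), (R)-TRIP [(R)-3,3'-bis(2,4,6-triisopropylphenyl)-1,1'-binaphthyl-2,2'-diyl hydrogen phosphate] (10 mol %), 4 Å MS, toluene, −20 °C; aq. NaHCO3 work-up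
Reagents that add atoms: allenylboronic acid pinacol ester, C=C=CB1OC(C)(C)C(C)(C)O1
Why: In this chiral Brønsted acid-catalysed asymmetric propargylation the phosphoric acid binds the boronate oxygen and the formyl hydrogen in a chair-like six-membered SE2' transition state, so that the allenylboronate should attack the Re face of the enal and set the C5 carbinol as (R).

Step 7
Reactants: 12 (4R,5E)-8-(tert-butyldimethylsilyloxy)-6-methyloct-5-en-1-yn-4-ol
Product: 13 (4R,5E)-4,8-bis(tert-butyldimethylsilyloxy)-6-methyloct-5-en-1-yne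
Conditions: TBSCl, imidazole, DMF, rt
Reagents that add atoms: tert-butyldimethylsilyl chloride, CC(C)(C)[Si](C)(C)Cl
Why: Standard silylation protects the secondary allylic alcohol so that it can neither quench nor ionise under the organoaluminium conditions that follow.

Step 8
Reactants: 13 (4R,5E)-4,8-bis(tert-butyldimethylsilyloxy)-6-methyloct-5-en-1-yne; 6 2-(bromomethyl)-6-methyl-1,4-bis(tert-butyldimethylsilyloxy)benzene
Product: 15 (2E,5R,6E)-1-[2,5-bis(tert-butyldimethylsilyloxy)-3-methylphenyl]-5,9-bis(tert-butyldimethylsilyloxy)-3,7-dimethylnona-2,6-diene, via alkenylalane 14 (not isolated)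
Conditions: Me3Al (2.5 equiv), Cp2ZrCl2 (0.3 equiv), CH2Cl2, 0 °C → rt; excess Me3Al removed in vacuo; then 6 (1.1 equiv), Pd(PPh3)4 (5 mol %), THF, rt
Reagents that add atoms: trimethylaluminium, C[Al](C)C
Why: Zirconium-catalysed syn-methylalumination of the terminal alkyne gives (E)-alkenylalane 14, and its Pd(PPh3)4-catalysed cross-coupling with benzylic bromide 6 (Negishi alkenylalane–benzyl halide coupling) should proceed with retention, installing ring A and the (E)-C2=C3 alkene in one flask.

Step 9
Reactants: 15 (2E,5R,6E)-1-[2,5-bis(tert-butyldimethylsilyloxy)-3-methylphenyl]-5,9-bis(tert-butyldimethylsilyloxy)-3,7-dimethylnona-2,6-diene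
Product: 16 (3E,5R,7E)-9-[2,5-bis(tert-butyldimethylsilyloxy)-3-methylphenyl]-5-(tert-butyldimethylsilyloxy)-3,7-dimethylnona-3,7-dien-1-ol
Conditions: CSA (0.1 equiv), MeOH/CH2Cl2 1:1, 0 °C
Reagents that add atoms: none
Why: Acid-catalysed methanolysis should cleave the unhindered primary alkyl silyl ether much faster than the secondary allylic one and the two aryl silyl ethers, which are comparatively stable to mild acid.

Step 10
Reactants: 16 (3E,5R,7E)-9-[2,5-bis(tert-butyldimethylsilyloxy)-3-methylphenyl]-5-(tert-butyldimethylsilyloxy)-3,7-dimethylnona-3,7-dien-1-ol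
Product: 17 (2E,5R,6E)-1-[2,5-bis(tert-butyldimethylsilyloxy)-3-methylphenyl]-5-(tert-butyldimethylsilyloxy)-9-iodo-3,7-dimethylnona-2,6-diene
Conditions: I2, PPh3, imidazole, CH2Cl2, 0 °C
Reagents that add atoms: iodine, II
Why: Appel-type iodination converts the primary alcohol into the iodide by SN2 displacement of an oxyphosphonium ion under buffered conditions that should spare the silyl ethers and the alkenes.

Step 11
Reactants: 3 4-methyl-2-(prop-2-yn-1-yl)furan (1.6 equiv); 17 (2E,5R,6E)-1-[2,5-bis(tert-butyldimethylsilyloxy)-3-methylphenyl]-5-(tert-butyldimethylsilyloxy)-9-iodo-3,7-dimethylnona-2,6-diene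
Product: 20 (2E,5R,6E,10E)-1-[2,5-bis(tert-butyldimethylsilyloxy)-3-methylphenyl]-5-(tert-butyldimethylsilyloxy)-3,7,11-trimethyl-12-(4-methylfuran-2-yl)dodeca-2,6,10-triene, via alkenylalane 18 (not isolated), via alkenylzinc chloride 19 (not isolated)
Conditions: 3, Me3Al (3.2 equiv), Cp2ZrCl2 (0.4 equiv), CH2Cl2, 0 °C → rt; volatiles removed in vacuo; ZnCl2 (1.6 equiv), THF, 0 °C; then 17 (1.0 equiv), Pd2(dba)3 (2 mol %), P(c-C5H9)3 (8 mol %), N-methylimidazole (1.2 equiv), THF/NMP 2:1, 80 °C
Reagents that add atoms: trimethylaluminium, C[Al](C)C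
Why: Proposed new method: Cp2ZrCl2-catalysed syn-methylalumination of the terminal alkyne of 3 places the methyl group on the internal carbon and aluminium on the terminal carbon to give (E)-alkenylalane 18, ZnCl2 moves the alkenyl group to zinc (19), and zerovalent palladium ligated by tricyclopentylphosphine then undergoes SN2-type oxidative addition into the primary C–I bond of 17, N-methylimidazole-assisted transmetalation with 19 and reductive elimination, which forges the CH2–CH= bond with retention of alkene geometry. The closest known reaction types are the one-flask Negishi methylalumination–palladium cross-coupling of terminal alkynes with aryl, alkenyl and benzyl halides (with ZnCl2 as transmetalation aid) and the Pd2(dba)3/tricyclopentylphosphine Negishi coupling of alkenylzinc halides with unactivated primary alkyl iodides; their merger on an alkyne-derived alane and a β-hydrogen-bearing alkyl iodide is the untested element. No ring is closed and no stereocentre is formed; the only stereochemical element created is the (E)-trisubstituted C10=C11 alkene, which is fixed by syn addition of C–Al across the alkyne and kept because both transmetalations and the reductive elimination retain configuration at the sp2 carbon. The step needs regioselective methyl delivery to the internal alkyne carbon, which the terminal alkyne with its unbranched furfuryl substituent secures; it needs alkenyl transfer in place of methyl transfer, which the faster migration of sp2 groups and the removal of excess Me3Al before ZnCl2 is added secure; and it needs reductive elimination to outrun β-hydride elimination from the homoallyl–palladium intermediate, for which the bulky electron-rich trialkylphosphine is chosen. The furan, the three silyl ethers and the skipped alkenes offer no acidic hydrogen or electrophilic site to the alkenylmetals, so alkyne, methyl and iodide are united in one flask and the last two C–C bonds and the last alkene geometry of the skeleton are set together.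

Step 12
Reactants: 20 (2E,5R,6E,10E)-1-[2,5-bis(tert-butyldimethylsilyloxy)-3-methylphenyl]-5-(tert-butyldimethylsilyloxy)-3,7,11-trimethyl-12-(4-methylfuran-2-yl)dodeca-2,6,10-triene
Product: 21 2-[(2E,5R,6E,10E)-5-hydroxy-3,7,11-trimethyl-12-(4-methylfuran-2-yl)dodeca-2,6,10-trien-1-yl]-6-methylbenzene-1,4-diol
Conditions: TBAF (6 equiv), AcOH (6 equiv), THF, 0 °C → rt, under Ar; aq. Na2S2O4 work-up
Reagents that add atoms: none
Why: Fluoride cleaves the three Si–O bonds while acetic acid buffers the phenoxides and the alkoxide, so the furan, the skipped alkenes and the air-sensitive hydroquinone should survive and the C5 configuration is untouched.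

**Compound list**
1 | 4-methylfuran-2(5H)-one | O=C1C=C(C)CO1 | starting material
2 | 4-methyl-2-(prop-2-yn-1-yl)-2,5-dihydrofuran-2-ol (cyclic hemiketal, formed in the flask) | OC1(CC#C)C=C(C)CO1 | intermediate
3 | 4-methyl-2-(prop-2-yn-1-yl)furan | C#CCc1cc(C)co1 | intermediate
4 | 2,6-dimethylbenzene-1,4-diol | Cc1cc(O)cc(C)c1O | starting material
5 | 2,6-dimethyl-1,4-bis(tert-butyldimethylsilyloxy)benzene | Cc1cc(O[Si](C)(C)C(C)(C)C)cc(C)c1O[Si](C)(C)C(C)(C)C | intermediate
6 | 2-(bromomethyl)-6-methyl-1,4-bis(tert-butyldimethylsilyloxy)benzene | BrCc1cc(O[Si](C)(C)C(C)(C)C)cc(C)c1O[Si](C)(C)C(C)(C)C | intermediate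
7 | tert-butyl(but-3-yn-1-yloxy)dimethylsilane | C#CCCO[Si](C)(C)C(C)(C)C | starting material
8 | dimethyl[(1E)-4-(tert-butyldimethylsilyloxy)-2-methylbut-1-en-1-yl]alane (formed in the flask) | C[Al](C)/C=C(\C)CCO[Si](C)(C)C(C)(C)C | intermediate
9 | lithium butyl(dimethyl)[(1E)-4-(tert-butyldimethylsilyloxy)-2-methylbut-1-en-1-yl]alanate (formed in the flask) | [Li+].CCCC[Al-](C)(C)/C=C(\C)CCO[Si](C)(C)C(C)(C)C | intermediate
10 | (2E)-5-(tert-butyldimethylsilyloxy)-3-methylpent-2-en-1-ol | OC/C=C(\C)CCO[Si](C)(C)C(C)(C)C | intermediate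
11 | (2E)-5-(tert-butyldimethylsilyloxy)-3-methylpent-2-enal | O=C/C=C(\C)CCO[Si](C)(C)C(C)(C)C | intermediate
12 | (4R,5E)-8-(tert-butyldimethylsilyloxy)-6-methyloct-5-en-1-yn-4-ol | C/C(=C\[C@H](O)CC#C)CCO[Si](C)(C)C(C)(C)C | intermediate
13 | (4R,5E)-4,8-bis(tert-butyldimethylsilyloxy)-6-methyloct-5-en-1-yne | C/C(=C\[C@H](O[Si](C)(C)C(C)(C)C)CC#C)CCO[Si](C)(C)C(C)(C)C | intermediate
14 | dimethyl[(1E,4R,5E)-4,8-bis(tert-butyldimethylsilyloxy)-2,6-dimethylocta-1,5-dien-1-yl]alane (formed in the flask) | C/C(=C\[C@H](O[Si](C)(C)C(C)(C)C)C/C(C)=C/[Al](C)C)CCO[Si](C)(C)C(C)(C)C | intermediate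
15 | (2E,5R,6E)-1-[2,5-bis(tert-butyldimethylsilyloxy)-3-methylphenyl]-5,9-bis(tert-butyldimethylsilyloxy)-3,7-dimethylnona-2,6-diene | C/C(=C\[C@H](O[Si](C)(C)C(C)(C)C)C/C(C)=C/Cc1cc(O[Si](C)(C)C(C)(C)C)cc(C)c1O[Si](C)(C)C(C)(C)C)CCO[Si](C)(C)C(C)(C)C | intermediate
16 | (3E,5R,7E)-9-[2,5-bis(tert-butyldimethylsilyloxy)-3-methylphenyl]-5-(tert-butyldimethylsilyloxy)-3,7-dimethylnona-3,7-dien-1-ol | C/C(=C\[C@H](O[Si](C)(C)C(C)(C)C)C/C(C)=C/Cc1cc(O[Si](C)(C)C(C)(C)C)cc(C)c1O[Si](C)(C)C(C)(C)C)CCO | intermediate
17 | (2E,5R,6E)-1-[2,5-bis(tert-butyldimethylsilyloxy)-3-methylphenyl]-5-(tert-butyldimethylsilyloxy)-9-iodo-3,7-dimethylnona-2,6-diene | C/C(=C\[C@H](O[Si](C)(C)C(C)(C)C)C/C(C)=C/Cc1cc(O[Si](C)(C)C(C)(C)C)cc(C)c1O[Si](C)(C)C(C)(C)C)CCI | intermediate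
18 | dimethyl[(1E)-2-methyl-3-(4-methylfuran-2-yl)prop-1-en-1-yl]alane (formed in the flask) | C[Al](C)/C=C(\C)Cc1cc(C)co1 | intermediate
19 | chloro[(1E)-2-methyl-3-(4-methylfuran-2-yl)prop-1-en-1-yl]zinc (formed in the flask) | Cl[Zn]/C=C(\C)Cc1cc(C)co1 | intermediate
20 | (2E,5R,6E,10E)-1-[2,5-bis(tert-butyldimethylsilyloxy)-3-methylphenyl]-5-(tert-butyldimethylsilyloxy)-3,7,11-trimethyl-12-(4-methylfuran-2-yl)dodeca-2,6,10-triene | C/C(=C\[C@H](O[Si](C)(C)C(C)(C)C)C/C(C)=C/Cc1cc(O[Si](C)(C)C(C)(C)C)cc(C)c1O[Si](C)(C)C(C)(C)C)CC/C=C(\C)Cc1cc(C)co1 | intermediate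
21 | 2-[(2E,5R,6E,10E)-5-hydroxy-3,7,11-trimethyl-12-(4-methylfuran-2-yl)dodeca-2,6,10-trien-1-yl]-6-methylbenzene-1,4-diol | C/C(=C\[C@H](O)C/C(C)=C/Cc1cc(O)cc(C)c1O)CC/C=C(\C)Cc1cc(C)co1 | target

**Step count and risks**
Total steps: 12. Longest linear sequence: 9 steps (7 to 21, steps 4 to 12).

Steps most likely to fail:

1. Step 11 (bears the label "Proposed new method:"). What may go wrong: β-hydride elimination from the homoallyl–palladium intermediate to a conjugated diene, transfer of methyl in place of the alkenyl group, deactivation of the palladium catalyst by aluminium and zirconium residues, and partial loss of the aryl silyl ethers in hot NMP. The fallback uses known chemistry with the polarity of the two partners reversed; it sets out from 3 and 17 and comes back at 20. Alkyne 3 would be methylaluminated as in step 11 to 18 and quenched with I2 (THF, −30 °C) to give 2-[(2E)-3-iodo-2-methylprop-2-en-1-yl]-4-methylfuran F1. Iodide 17 would be converted by direct zinc insertion (Zn dust, LiCl, THF, 40 °C) into the alkylzinc iodide iodo[(3E,5R,7E)-9-[2,5-bis(tert-butyldimethylsilyloxy)-3-methylphenyl]-5-(tert-butyldimethylsilyloxy)-3,7-dimethylnona-3,7-dien-1-yl]zinc F2. Pd(PPh3)4-catalysed Negishi homoallyl–alkenyl coupling of F2 with F1 (THF, rt) should then give 20 with retention of the (E)-geometry.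

2. Step 1. What may go wrong: ring opening of the magnesium hemiketalate followed by a second addition, γ-deprotonation of the butenolide by the Grignard reagent, and competing delivery of an allenyl group. The fallback replaces the direct lactone addition by an acyclic acylation that cannot over-add; it sets out from 1 and comes back at 3. Aminolysis of 1 with Me2AlN(OMe)Me (from Me3Al and N,O-dimethylhydroxylamine hydrochloride, CH2Cl2, 0 °C) would give (2Z)-4-hydroxy-N-methoxy-N,3-dimethylbut-2-enamide F3, which would be silylated at once (TBSCl, imidazole) to (2Z)-4-(tert-butyldimethylsilyloxy)-N-methoxy-N,3-dimethylbut-2-enamide F4 to prevent relactonisation. Addition of allenylmagnesium bromide (Et2O, −78 °C) should stop at the ketone (5Z)-7-(tert-butyldimethylsilyloxy)-6-methylhept-5-en-1-yn-4-one F5 because of the chelated tetrahedral intermediate. Aqueous HCl in THF would then remove the silyl group, and the (Z)-hydroxy enone should close to hemiketal 2 and dehydrate to 3.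

3. Step 6. What may go wrong: poor enantioface discrimination or slow addition with the β,β-disubstituted enal, giving 12 of insufficient enantiomeric purity. The fallback replaces asymmetric induction by a resolution; it sets out from 11 and comes back at 12. Barbier propargylation of 11 (propargyl bromide, Zn dust, THF, 0 °C) would give racemic (5E)-8-(tert-butyldimethylsilyloxy)-6-methyloct-5-en-1-yn-4-ol F6. Lipase-catalysed acylation (Novozym 435, vinyl acetate, MTBE, rt) should acylate the (R)-enantiomer preferentially according to the Kazlauskas rule (alkenyl as the large group, propargyl as the medium group), giving (4R,5E)-8-(tert-butyldimethylsilyloxy)-6-methyloct-5-en-1-yn-4-yl acetate F7 and leaving (4S,5E)-8-(tert-butyldimethylsilyloxy)-6-methyloct-5-en-1-yn-4-ol F8 behind. Methanolysis of F7 (K2CO3, MeOH, 0 °C) returns 12.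

**Further compounds**
F1 | step 11 | 2-[(2E)-3-iodo-2-methylprop-2-en-1-yl]-4-methylfuran | I/C=C(\C)Cc1cc(C)co1
F2 | step 11 | iodo[(3E,5R,7E)-9-[2,5-bis(tert-butyldimethylsilyloxy)-3-methylphenyl]-5-(tert-butyldimethylsilyloxy)-3,7-dimethylnona-3,7-dien-1-yl]zinc | C/C(=C\[C@H](O[Si](C)(C)C(C)(C)C)C/C(C)=C/Cc1cc(O[Si](C)(C)C(C)(C)C)cc(C)c1O[Si](C)(C)C(C)(C)C)CC[Zn]I
F3 | step 1 | (2Z)-4-hydroxy-N-methoxy-N,3-dimethylbut-2-enamide | CON(C)C(=O)/C=C(C)\CO
F4 | step 1 | (2Z)-4-(tert-butyldimethylsilyloxy)-N-methoxy-N,3-dimethylbut-2-enamide | CON(C)C(=O)/C=C(C)\CO[Si](C)(C)C(C)(C)C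
F5 | step 1 | (5Z)-7-(tert-butyldimethylsilyloxy)-6-methylhept-5-en-1-yn-4-one | C#CCC(=O)/C=C(C)\CO[Si](C)(C)C(C)(C)C
F6 | step 6 | racemic (5E)-8-(tert-butyldimethylsilyloxy)-6-methyloct-5-en-1-yn-4-ol | C/C(=C\C(O)CC#C)CCO[Si](C)(C)C(C)(C)C
F7 | step 6 | (4R,5E)-8-(tert-butyldimethylsilyloxy)-6-methyloct-5-en-1-yn-4-yl acetate | C/C(=C\[C@H](OC(C)=O)CC#C)CCO[Si](C)(C)C(C)(C)C
F8 | step 6 | (4S,5E)-8-(tert-butyldimethylsilyloxy)-6-methyloct-5-en-1-yn-4-ol | C/C(=C\[C@@H](O)CC#C)CCO[Si](C)(C)C(C)(C)C
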